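## Structural features

The target is a 14-membered carbocycle (C1, C2, C3, C6–C16) fused across its C3–C6 edge to an α-methylbutenolide (O–C5(=O)–C4(CH3)=C3, ring oxygen on C6). The large ring carries two E-trisubstituted alkenes (C7=C8 and C15=C16, each with a methyl group), a trisubstituted epoxide at C11–C12 (methyl on C12) and an allylic acetate at C1. There are four stereocentres, 1R, 6R, 11S and 12R: C11 and C12 are adjacent in the epoxide, C1 and C6 flank the butenolide carbon C3, and the two pairs are remote from each other. The epoxide is cis with respect to the ring (C10 and C13 on the same side), so it cannot come from epoxidation of an E-alkene. C6–H is both the γ-hydrogen of the butenolide and allylic, hence easily removed by base, and C6–O is an allylic ester bond; the epoxide is acid-sensitive and the C1 acetate is an allylic ester open to zerovalent palladium and to base. The real difficulty is to close the 14-membered ring without exposing C6–H to base and to bring in the cis-epoxide and the acetate late. The feature exploited is that C9 is the primary allylic terminus of C7=C8 while C10 is α to C11, which can be carried as a ketone: C9–C10 is an allyl–enolate bond, and inserting CO2 between C10 and an oxygen on C9 turns the carbocycle into a 16-membered allyl β-keto lactone. C12 with its methyl group, its oxygen and the C13–C16/C1 chain maps onto (R)-linalool, and C6–C9 onto a glyceraldehyde–propionate unit.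

## Logic of the disconnections

31 ⇒ 30. The C11–O bond of the epoxide is cut to the 11R,12R-diol. Closing it by Mitsunobu cyclodehydration inverts C11 and keeps C12, which gives the cis-epoxide from a ketone-derived carbinol. The gain is that the acid-sensitive epoxide appears only in the last step. The demand is that C1 already carries its acetate, so that only the diol can react.

30 ⇒ 26 (through 29, 28, 27). No skeletal bond is cut. The C11 carbinol goes back to the ketone and the acetate to a silyl ether, because an allylic acetate cannot be present when palladium is used. Both silyl ethers of 26 are tert-butyldimethylsilyl; the secondary one at C1 is cleaved before the tertiary one at C12. The demand is a reagent-controlled reduction to 11R on the silyl-protected ketone; chelation control on the free hydroxy ketone would favour 11S.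

26 ⇒ 25. The C9–C10 bond is cut and CO2 is inserted between C10 and an oxygen on C9. This replaces a 14-membered C–C ring closure by a ring contraction of a lactone. The forward step needs ionisation at C9–O only, attack at C9 and not C7, and retention of the E-alkene.

25 ⇒ 23. The lactone C–O bond at C9 is cut to a primary allylic alcohol and a tert-butyl β-keto ester. The forward closure runs through an acylketene under neutral thermal conditions, so C6–H meets no base. It needs high dilution and a protected C12 oxygen.

23 ⇒ 20. The butenolide is opened at C3=C4 and at the acyl C5–O6 bond, leading back to an α-hydroxy ketone (C3 ketone, C6 hydroxyl) and a phosphonopropionate. The gain is an open chain with one carbonyl-based handle. The forward step needs a base mild enough to leave C6–H and the β-silyloxy ketone untouched.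

20 ⇒ 10 + 16. The C1–C2 bond is cut as an aldol bond between a methyl ketone and an enal; this halves the molecule. The forward step must enolise 10 at the methyl group only and set 1R by reagent control, since C6 is four atoms away and protected as a weakly directing silyl ether.

10 ⇒ 1 + 2. C7=C8 is cut as a Wittig bond, and C2–C3 as a methyl addition to a C3 aldehyde. C6 is taken unchanged from 1. The demand is differentiation of the two hydroxyl groups after acetonide removal, met by selective oxidation of the primary silyl ether.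

16 ⇒ 11. The C1 aldehyde comes from allylic oxidation of the E-methyl group, the carboxyl carbon is attached to C10 by enolate acylation, and the C11 ketone comes from the vinyl group. All ten carbons and C12 come from 11. The demand is Markovnikov oxidation at a hindered vinyl group next to a quaternary silyloxy carbon.

## Other disconnections considered

Alternative 1: The butenolide is cut at C2–C3, C4–C5 and C5–O. In the forward step the magnesium alkoxide of propargylic alcohol A1 (C6 carbinol with a propynyl group, C7–C14 chain with the epoxide) directs anti-addition of Grignard reagent A2 across C3≡C4; CO2 traps the C4–Mg bond and acid closes the lactone to A3.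
- In favour: three bonds and the tetrasubstituted alkene are formed in one flask with fixed regiochemistry. The lactone closes under acid, so C6–H never sees base; on this point it is better than the chosen plan, whose HWE step uses an amine base. A1 is within reach of asymmetric alkynylation, which is equal to the chiral-pool source of C6.
- Against: alkoxide-directed carbomagnesiation is dependable mainly for allyl-type reagents; A2 is an alkyl reagent with two β-oxygens and may add slowly or fragment. The epoxide of A1 must survive the Grignard reagent and MgBr2 with heating. A3 is still acyclic and lacks C15 and C16, so the ring would be closed across C16–C1 by an alkenyl-metal addition that creates C1 late and without a reliable control element.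
- Comparison: on structure, the heterocycle is made faster, but ring closure and C1 stay open, whereas the chosen plan solves both. On mechanism, polar organomagnesium chemistry next to an epoxide stands against neutral ion-pair chemistry with the epoxide installed last. On step economy the two are about equal once the macrocyclisation is added.

Alternative 2: The cut is C3–C6, C4–C5 and C5–O at once. The linear enal–silylalkyne A4 would combine with CO on a low-valent metal such as Cp2Ti(PMe3)2 or Mo(CO)6 (oxametallacycle, CO insertion, reductive elimination) to give A5.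
- In favour: it is the most convergent plan. Both rings and three bonds form in one step, all carbons and the epoxide are in place, and the silyl group fixes the alkyne regiochemistry. On paper its step economy is better than that of the chosen plan.
- Against: hetero-Pauson–Khand reactions are established where a short tether forces a five- or six-membered carbocycle; an eleven-atom tether gives no such help and intermolecular coupling would compete. The aldehyde is a conjugated enal. C6 is created with only remote stereocentres to guide it. Low-valent titanium can open or deoxygenate epoxides. The silyl group must still be exchanged for methyl on a base-sensitive butenolide.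
- Comparison: the chosen plan takes C6 from the chiral pool, which is better; it relies on reaction types that tolerate large rings, and it keeps the epoxide out of all metal-mediated steps. It pays for this with two macrocyclic steps in place of one.

Alternative 3: The cut is C1–C2, used as the ring-closing bond. The boron enolate of the C3 methyl ketone in seco compound A6 would add to the C1 enal of the same molecule to give A7; the butenolide and the acetate follow.
- In favour: it is the same aldol bond as in the chosen plan but also closes the ring, so macrolactonisation, ring contraction and much protecting-group work disappear. It is clearly shorter, and on step economy it is the better plan. The C6 benzyl-type ether may give 1,4-induction without a chiral reagent. No allylic ester has to face palladium. The epoxide could be made early on an open chain, which is equal to or safer than the late reduction and cyclodehydration.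
- Against: enolisation must be done on a molecule that already holds the aldehyde, and at high dilution, where it is slow. The chloroborane is a Lewis acid towards the epoxide. Facial selectivity in a 14-membered transition state depends on ring strain as much as on C6. The butenolide must then be annulated onto a macrocyclic β-oxygenated ketone that can eliminate under the HWE base.
- Comparison: the chosen plan runs the same aldol between two fragments, where stoichiometry and reagent control are simple, and builds the butenolide before any ring exists. It accepts about six more steps for that.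

Key step: step 20

Remark: the configurations of 25 and 26 were checked against 31 and are consistent (1R, 6R and 12R throughout; 11S arises by inversion of an 11R carbinol). The only change to these two compounds is a tert-butyldimethylsilyl group on the C12 oxygen. Locants C1–C16 are those of the first section; commercial 1 and 11 are taken as single enantiomers.

## Steps

Step 1
Reactants: 1 (S)-2,3-O-isopropylideneglyceraldehyde; 2 ethyl 2-(triphenylphosphoranylidene)propanoate
Product: 3 ethyl (2E)-3-[(4R)-2,2-dimethyl-1,3-dioxolan-4-yl]-2-methylprop-2-enoate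
Conditions: CH2Cl2, 0 °C to rt
Reagents that add atoms: none
Why: Wittig reaction of a stabilised α-methyl ylide, which should give the E-trisubstituted enoate (C7=C8); C6 is taken unchanged from 1 and only its descriptor changes.

Step 2
Reactants: 3 ethyl (2E)-3-[(4R)-2,2-dimethyl-1,3-dioxolan-4-yl]-2-methylprop-2-enoate
Product: 4 (2E)-3-[(4R)-2,2-dimethyl-1,3-dioxolan-4-yl]-2-methylprop-2-en-1-ol
Conditions: i-Bu2AlH, CH2Cl2, −78 °C; aq. KNaC4H4O6
Reagents that add atoms: none
Why: 1,2-Reduction of the enoate to the allylic alcohol (C9–OH); the acetal and the alkene geometry are not affected.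

Step 3
Reactants: 4 (2E)-3-[(4R)-2,2-dimethyl-1,3-dioxolan-4-yl]-2-methylprop-2-en-1-ol
Product: 5 (4R)-4-{(1E)-3-[(4-methoxybenzyl)oxy]-2-methylprop-1-en-1-yl}-2,2-dimethyl-1,3-dioxolane
Conditions: NaH, 4-methoxybenzyl chloride, n-Bu4NI (cat.), THF, 0 °C to rt
Reagents that add atoms: 4-methoxybenzyl chloride, COc1ccc(CCl)cc1
Why: Williamson etherification; the 4-methoxybenzyl ether is later removed oxidatively under neutral conditions, orthogonal to all silyl ethers.

Step 4
Reactants: 5 (4R)-4-{(1E)-3-[(4-methoxybenzyl)oxy]-2-methylprop-1-en-1-yl}-2,2-dimethyl-1,3-dioxolane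
Product: 6 (2R,3E)-5-[(4-methoxybenzyl)oxy]-4-methylpent-3-ene-1,2-diol
Conditions: AcOH/H2O (4:1), 40 °C
Reagents that add atoms: none
Why: Mild acetal hydrolysis; the allylic ether and the secondary allylic carbinol should tolerate aqueous acetic acid.

Step 5
Reactants: 6 (2R,3E)-5-[(4-methoxybenzyl)oxy]-4-methylpent-3-ene-1,2-diol
Product: 7 (2R,3E)-5-[(4-methoxybenzyl)oxy]-4-methyl-1,2-bis[(triethylsilyl)oxy]pent-3-ene
Conditions: Et3SiCl, imidazole, CH2Cl2, 0 °C
Reagents that add atoms: chlorotriethylsilane, CC[Si](Cl)(CC)CC
Why: Exhaustive silylation; the two triethylsilyl ethers are told apart in the next step by their primary or secondary position.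

Step 6
Reactants: 7 (2R,3E)-5-[(4-methoxybenzyl)oxy]-4-methyl-1,2-bis[(triethylsilyl)oxy]pent-3-ene
Product: 8 (2R,3E)-5-[(4-methoxybenzyl)oxy]-4-methyl-2-[(triethylsilyl)oxy]pent-3-enal
Conditions: (COCl)2, DMSO, CH2Cl2, −78 to −30 °C; Et3N, −78 to 0 °C; used crude
Reagents that add atoms: none
Why: Under Swern conditions a primary triethylsilyl ether is cleaved and oxidised to the aldehyde while the secondary one stays; the C3 aldehyde is obtained without a separate deprotection and is used at once because its α-centre (C6) is labile.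

Step 7
Reactants: 8 (2R,3E)-5-[(4-methoxybenzyl)oxy]-4-methyl-2-[(triethylsilyl)oxy]pent-3-enal
Product: 9 (3R,4E)-6-[(4-methoxybenzyl)oxy]-5-methyl-3-[(triethylsilyl)oxy]hex-4-en-2-ol (both C2 epimers)
Conditions: MeMgBr, Et2O, −78 °C
Reagents that add atoms: methylmagnesium bromide, C[Mg]Br
Why: Grignard addition brings in C2; the new carbinol centre is oxidised in the next step, so its configuration is irrelevant, and the low temperature protects C6.

Step 8
Reactants: 9 (3R,4E)-6-[(4-methoxybenzyl)oxy]-5-methyl-3-[(triethylsilyl)oxy]hex-4-en-2-ol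
Product: 10 (3R,4E)-6-[(4-methoxybenzyl)oxy]-5-methyl-3-[(triethylsilyl)oxy]hex-4-en-2-one
Conditions: Dess–Martin periodinane, NaHCO3, CH2Cl2, 0 °C to rt
Reagents that add atoms: none
Why: Buffered Dess–Martin oxidation gives the methyl ketone without base, so the α-silyloxy β,γ-unsaturated ketone should keep its C6 configuration.

Step 9
Reactants: 11 (R)-linalool
Product: 12 tert-butyl{[(3R)-3,7-dimethylocta-1,6-dien-3-yl]oxy}dimethylsilane
Conditions: TBSOTf, 2,6-lutidine, CH2Cl2, −78 to 0 °C
Reagents that add atoms: tert-butyldimethylsilyl trifluoromethanesulfonate, CC(C)(C)[Si](C)(C)OS(=O)(=O)C(F)(F)F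
Why: The silyl triflate silylates the tertiary allylic alcohol; the tertiary tert-butyldimethylsilyl ether (future C12–O) is chosen to outlast every later step up to step 24.

Step 10
Reactants: 12 tert-butyl{[(3R)-3,7-dimethylocta-1,6-dien-3-yl]oxy}dimethylsilane
Product: 13 (3R)-3-[(tert-butyldimethylsilyl)oxy]-3,7-dimethyloct-6-en-2-one
Conditions: Pd(Quinox)Cl2 (5 mol %, Quinox = 2-(4,5-dihydrooxazol-2-yl)quinoline), AgSbF6 (12 mol %), aq. t-BuOOH, CH2Cl2, 0 °C to rt
Reagents that add atoms: tert-butyl hydroperoxide, CC(C)(C)OO
Why: Wacker-type oxidation of the terminal vinyl group to the methyl ketone (C11 ketone, C10 methyl); the quinoline–oxazoline palladium/peroxide variant is chosen because it gives methyl ketones from allylic ethers where O2/CuCl conditions tend towards aldehydes, and the trisubstituted alkene is not a substrate.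

Step 11
Reactants: 13 (3R)-3-[(tert-butyldimethylsilyl)oxy]-3,7-dimethyloct-6-en-2-one
Product: 14 tert-butyl (4R)-4-[(tert-butyldimethylsilyl)oxy]-4,8-dimethyl-3-oxonon-7-enoate
Conditions: LiN(i-Pr)2 (2.2 equiv), THF, −78 °C; Boc2O, −78 to 0 °C
Reagents that add atoms: di-tert-butyl dicarbonate, CC(C)(C)OC(=O)OC(=O)OC(C)(C)C
Why: C-acylation of a ketone lithium enolate with a dicarbonate; C12 is quaternary, so only the C10 methyl group can enolise, and the second equivalent of base stores the product as its stabilised enolate.

Step 12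
Reactants: 14 tert-butyl (4R)-4-[(tert-butyldimethylsilyl)oxy]-4,8-dimethyl-3-oxonon-7-enoate
Product: 16 tert-butyl (4R,7E)-4-[(tert-butyldimethylsilyl)oxy]-4,8-dimethyl-3,9-dioxonon-7-enoate, via allylic alcohol 15 (not isolated)
Conditions: SeO2 (0.5 equiv), t-BuOOH, salicylic acid (cat.), CH2Cl2, rt; then MnO2, CH2Cl2, rt
Reagents that add atoms: selenium dioxide, O=[Se]=O (oxygen donor, regenerated by tert-butyl hydroperoxide, CC(C)(C)OO)
Why: Allylic oxidation by SeO2 (ene reaction, then 2,3-shift) attacks the E-methyl group of the trisubstituted alkene, and MnO2 converges alcohol 15 and enal to the E-enal (C1 aldehyde); the mild peroxide protocol at room temperature is chosen to spare the β-keto ester methylene.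

Step 13
Reactants: 10 (3R,4E)-6-[(4-methoxybenzyl)oxy]-5-methyl-3-[(triethylsilyl)oxy]hex-4-en-2-one; 16 tert-butyl (4R,7E)-4-[(tert-butyldimethylsilyl)oxy]-4,8-dimethyl-3,9-dioxonon-7-enoate
Product: 18 tert-butyl (4R,7E,9R,12R,13E)-4-[(tert-butyldimethylsilyl)oxy]-9-hydroxy-15-[(4-methoxybenzyl)oxy]-4,8,14-trimethyl-3,11-dioxo-12-[(triethylsilyl)oxy]pentadeca-7,13-dienoate, via boron enolate 17 (not isolated)
Conditions: (−)-Ipc2BCl, Et3N, Et2O, −78 to 0 °C; then 16, −78 to −20 °C; MeOH, aq. NaH2PO4/Na2HPO4 (pH 7), H2O2, 0 °C
Reagents that add atoms: none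
Why: Boron aldol reaction of a methyl ketone: the hindered chloroborane and amine should enolise 10 at the methyl group (C2) only, and the isopinocampheyl ligands of the (−)-reagent are expected to direct the enolate to the re face of the enal, which gives 1R at the new carbinol (C9 of 18). The C6 silyl ether should exert only a weak 1,4-bias, so the reagent decides; the covalent boron enolate is weakly basic and should tolerate the β-keto ester of 16.

Step 14
Reactants: 18 tert-butyl (4R,7E,9R,12R,13E)-4-[(tert-butyldimethylsilyl)oxy]-9-hydroxy-15-[(4-methoxybenzyl)oxy]-4,8,14-trimethyl-3,11-dioxo-12-[(triethylsilyl)oxy]pentadeca-7,13-dienoate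
Product: 19 tert-butyl (4R,7E,9R,12R,13E)-4,9-bis[(tert-butyldimethylsilyl)oxy]-15-[(4-methoxybenzyl)oxy]-4,8,14-trimethyl-3,11-dioxo-12-[(triethylsilyl)oxy]pentadeca-7,13-dienoate
Conditions: TBSOTf, 2,6-lutidine, CH2Cl2, −78 °C
Reagents that add atoms: tert-butyldimethylsilyl trifluoromethanesulfonate, CC(C)(C)[Si](C)(C)OS(=O)(=O)C(F)(F)F
Why: Low-temperature silylation of the β-hydroxy ketone avoids retro-aldol cleavage and elimination; any silyl enol ether formed at the β-keto ester is hydrolysed on work-up or in step 15.

Step 15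
Reactants: 19 tert-butyl (4R,7E,9R,12R,13E)-4,9-bis[(tert-butyldimethylsilyl)oxy]-15-[(4-methoxybenzyl)oxy]-4,8,14-trimethyl-3,11-dioxo-12-[(triethylsilyl)oxy]pentadeca-7,13-dienoate
Product: 20 tert-butyl (4R,7E,9R,12R,13E)-4,9-bis[(tert-butyldimethylsilyl)oxy]-12-hydroxy-15-[(4-methoxybenzyl)oxy]-4,8,14-trimethyl-3,11-dioxopentadeca-7,13-dienoate
Conditions: HF·pyridine, pyridine, THF, 0 °C
Reagents that add atoms: none
Why: A secondary triethylsilyl ether is cleaved by buffered HF·pyridine far faster than secondary or tertiary tert-butyldimethylsilyl ethers, so only the C6 hydroxyl is freed.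

Step 16
Reactants: 20 tert-butyl (4R,7E,9R,12R,13E)-4,9-bis[(tert-butyldimethylsilyl)oxy]-12-hydroxy-15-[(4-methoxybenzyl)oxy]-4,8,14-trimethyl-3,11-dioxopentadeca-7,13-dienoate
Product: 21 tert-butyl (4R,7E,9R,12R,13E)-4,9-bis[(tert-butyldimethylsilyl)oxy]-12-{[2-(diethoxyphosphoryl)propanoyl]oxy}-15-[(4-methoxybenzyl)oxy]-4,8,14-trimethyl-3,11-dioxopentadeca-7,13-dienoate (epimers at the phosphonate carbon)
Conditions: 2-(diethoxyphosphoryl)propanoic acid, EDC·HCl, DMAP (cat.), CH2Cl2, 0 °C to rt
Reagents that add atoms: 2-(diethoxyphosphoryl)propanoic acid, CCOP(=O)(OCC)C(C)C(=O)O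
Why: Carbodiimide esterification of the α-hydroxy ketone brings in C4, its methyl group and C5; the stereocentre at the phosphonate carbon is lost in the next step.

Step 17
Reactants: 21 tert-butyl (4R,7E,9R,12R,13E)-4,9-bis[(tert-butyldimethylsilyl)oxy]-12-{[2-(diethoxyphosphoryl)propanoyl]oxy}-15-[(4-methoxybenzyl)oxy]-4,8,14-trimethyl-3,11-dioxopentadeca-7,13-dienoate
Product: 22 tert-butyl (4R,7E,9R)-4,9-bis[(tert-butyldimethylsilyl)oxy]-10-{(2R)-2-[(1E)-3-[(4-methoxybenzyl)oxy]-2-methylprop-1-en-1-yl]-4-methyl-5-oxo-2,5-dihydrofuran-3-yl}-4,8-dimethyl-3-oxodec-7-enoate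
Conditions: LiCl, i-Pr2NEt (3 equiv), MeCN, 0 °C to rt
Reagents that add atoms: none
Why: Intramolecular Horner–Wadsworth–Emmons reaction onto the C3 ketone closes the butenolide (C3=C4); lithium chelation lets a tertiary amine deprotonate the phosphonate, which should spare C6–H and the β-silyloxy ketone, and the β-keto ester is only a spectator acid.

Step 18
Reactants: 22 tert-butyl (4R,7E,9R)-4,9-bis[(tert-butyldimethylsilyl)oxy]-10-{(2R)-2-[(1E)-3-[(4-methoxybenzyl)oxy]-2-methylprop-1-en-1-yl]-4-methyl-5-oxo-2,5-dihydrofuran-3-yl}-4,8-dimethyl-3-oxodec-7-enoate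
Product: 23 tert-butyl (4R,7E,9R)-4,9-bis[(tert-butyldimethylsilyl)oxy]-10-{(2R)-2-[(1E)-3-hydroxy-2-methylprop-1-en-1-yl]-4-methyl-5-oxo-2,5-dihydrofuran-3-yl}-4,8-dimethyl-3-oxodec-7-enoate
Conditions: DDQ, CH2Cl2/aq. NaH2PO4/Na2HPO4 (pH 7), 0 °C
Reagents that add atoms: none
Why: Oxidative cleavage of the 4-methoxybenzyl ether under neutral conditions frees the primary allylic C9 hydroxyl without touching the silyl ethers or C6–H.

Step 19
Reactants: 23 tert-butyl (4R,7E,9R)-4,9-bis[(tert-butyldimethylsilyl)oxy]-10-{(2R)-2-[(1E)-3-hydroxy-2-methylprop-1-en-1-yl]-4-methyl-5-oxo-2,5-dihydrofuran-3-yl}-4,8-dimethyl-3-oxodec-7-enoate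
Product: 25 16-membered allyl β-keto macrolactone (1R,6R,12R;7E,15E) with C1 and C12 tert-butyldimethylsilyl ethers, via acylketene 24 (not isolated)
Conditions: toluene, 110 °C, syringe-pump addition (final 1 mM)
Reagents that add atoms: none
Why: Thermal loss of tert-butanol from the tert-butyl β-keto ester gives acylketene 24, which the primary C9 hydroxyl traps (acylketene macrolactonisation); the conditions are neutral, and the silyl ether on C12 keeps that oxygen from attacking the ketene.

Step 20
Reactants: 25 16-membered allyl β-keto macrolactone (1R,6R,12R;7E,15E) with C1 and C12 tert-butyldimethylsilyl ethers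
Product: 26 14-membered C11 ketone (1R,6R,12R;7E,15E) with C1 and C12 tert-butyldimethylsilyl ethers
Conditions: Pd(PPh3)4 (10 mol %), degassed THF (2 mM), 25 to 45 °C
Reagents that add atoms: none
Why: Zerovalent palladium ionises the primary allylic C9–O bond of 25 to a cationic π-allyl complex (C7–C8–C9) paired with the β-keto carboxylate, which loses CO2 to give the C10 enolate; bond formation between C10 and the unsubstituted terminus C9 then releases the catalyst. The closest known reaction type is the palladium-catalysed decarboxylative allylation of allyl β-keto esters (the catalytic counterpart of the Carroll rearrangement, within Tsuji–Trost chemistry), here run as a ring contraction. The 16-membered lactone is opened and a 14-membered carbocycle is closed in which all three allyl carbons stay in the ring (attack at the distal terminus C9); attack at C7 would give a 12-membered ring with an exocyclic alkene. No stereocentre is formed, since C10 is a methylene group, and C1, C6 and C12 are spectators. Attack at C9 is expected because C7 is secondary and flanked by the C8 methyl group and the butenolide-bearing C6, and triphenylphosphine complexes send soft enolates to the less substituted terminus. The E geometry of C7=C8 should persist because syn–anti exchange would need a σ-bond from palladium to the hindered C7. Ionisation of the secondary allylic C6–O lactone bond should be slower than that of the primary ester, whose leaving group is removed irreversibly by decarboxylation, and the silyl ether at C1 is no leaving group. High dilution in a weakly polar solvent should keep the ion pair together, so that recombination is intramolecular and the enolate is consumed before it can deprotonate C6–H.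

Step 21
Reactants: 26 14-membered C11 ketone (1R,6R,12R;7E,15E) with C1 and C12 tert-butyldimethylsilyl ethers
Product: 27 C1 alcohol of the 14-membered C11 ketone (C12 silyl ether kept)
Conditions: HF·pyridine, pyridine, THF, 0 °C to rt
Reagents that add atoms: none
Why: The secondary allylic silyl ether at C1 is cleaved much faster than the tertiary one at C12; buffered fluoride in acid form does not touch C6–H.

Step 22
Reactants: 27 C1 alcohol of the 14-membered C11 ketone (C12 silyl ether kept)
Product: 28 C1 acetate of the 14-membered C11 ketone (C12 silyl ether kept)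
Conditions: Ac2O, pyridine, DMAP (cat.), CH2Cl2, 0 °C
Reagents that add atoms: acetic anhydride, CC(=O)OC(C)=O
Why: Acetylation of the only free hydroxyl; the acetate is installed after the palladium step, so it is never exposed to zerovalent palladium.

Step 23
Reactants: 28 C1 acetate of the 14-membered C11 ketone (C12 silyl ether kept)
Product: 29 (11R)-carbinol with C1 acetate and C12 tert-butyldimethylsilyl ether
Conditions: (S)-2-methyl-CBS-oxazaborolidine (1 equiv), catecholborane, toluene, −78 to −30 °C
Reagents that add atoms: none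
Why: Corey–Bakshi–Shibata reduction: the ketone lies between a methylene group (small) and the quaternary silyloxy carbon C12 (large), so the (S)-catalyst should deliver hydride to give 11R. The polar Felkin–Anh preference of the α-silyloxy ketone has the same sense, and catecholborane leaves alkenes, lactone and acetate alone.

Step 24
Reactants: 29 (11R)-carbinol with C1 acetate and C12 tert-butyldimethylsilyl ether
Product: 30 (11R,12R)-diol with C1 acetate
Conditions: 48% aq. HF, MeCN, 0 °C to rt
Reagents that add atoms: none
Why: Aqueous HF cleaves the hindered tertiary silyl ether; this is done before the epoxide exists, and the acetate, the lactone and the alkenes should tolerate the acid.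

Step 25
Reactants: 30 (11R,12R)-diol with C1 acetate
Product: 31 target CNP0302675.1 (1R,6R,11S,12R;7E,15E)
Conditions: PPh3, DIAD, THF, 0 to 50 °C
Reagents that add atoms: none
Why: Mitsunobu cyclodehydration: the secondary C11 hydroxyl is activated as the oxyphosphonium ion and displaced from the rear by the tertiary C12 oxygen. C11 is inverted to S and C12 retained, giving the cis-epoxide under neutral conditions that spare the acetate and C6–H.

## Compound list

1 | (S)-2,3-O-isopropylideneglyceraldehyde | CC1(C)OC[C@@H](C=O)O1 | starting material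
2 | ethyl 2-(triphenylphosphoranylidene)propanoate | CCOC(=O)C(C)=P(c1ccccc1)(c1ccccc1)c1ccccc1 | starting material
3 | ethyl (2E)-3-[(4R)-2,2-dimethyl-1,3-dioxolan-4-yl]-2-methylprop-2-enoate | CC1(C)OC[C@@H](/C=C(\C)C(=O)OCC)O1 | intermediate
4 | (2E)-3-[(4R)-2,2-dimethyl-1,3-dioxolan-4-yl]-2-methylprop-2-en-1-ol | CC1(C)OC[C@@H](/C=C(\C)CO)O1 | intermediate
5 | (4R)-4-{(1E)-3-[(4-methoxybenzyl)oxy]-2-methylprop-1-en-1-yl}-2,2-dimethyl-1,3-dioxolane | CC1(C)OC[C@@H](/C=C(\C)COCc2ccc(OC)cc2)O1 | intermediate
6 | (2R,3E)-5-[(4-methoxybenzyl)oxy]-4-methylpent-3-ene-1,2-diol | OC[C@H](O)/C=C(\C)COCc1ccc(OC)cc1 | intermediate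
7 | (2R,3E)-5-[(4-methoxybenzyl)oxy]-4-methyl-1,2-bis[(triethylsilyl)oxy]pent-3-ene | CC[Si](CC)(CC)OC[C@H](O[Si](CC)(CC)CC)/C=C(\C)COCc1ccc(OC)cc1 | intermediate
8 | (2R,3E)-5-[(4-methoxybenzyl)oxy]-4-methyl-2-[(triethylsilyl)oxy]pent-3-enal | O=C[C@H](O[Si](CC)(CC)CC)/C=C(\C)COCc1ccc(OC)cc1 | intermediate
9 | (3R,4E)-6-[(4-methoxybenzyl)oxy]-5-methyl-3-[(triethylsilyl)oxy]hex-4-en-2-ol, both C2 epimers | CC(O)[C@H](O[Si](CC)(CC)CC)/C=C(\C)COCc1ccc(OC)cc1 | intermediate
10 | (3R,4E)-6-[(4-methoxybenzyl)oxy]-5-methyl-3-[(triethylsilyl)oxy]hex-4-en-2-one | CC(=O)[C@H](O[Si](CC)(CC)CC)/C=C(\C)COCc1ccc(OC)cc1 | intermediate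
11 | (R)-linalool, (3R)-3,7-dimethylocta-1,6-dien-3-ol | C=C[C@](C)(O)CCC=C(C)C | starting material
12 | tert-butyl{[(3R)-3,7-dimethylocta-1,6-dien-3-yl]oxy}dimethylsilane | C=C[C@](C)(O[Si](C)(C)C(C)(C)C)CCC=C(C)C | intermediate
13 | (3R)-3-[(tert-butyldimethylsilyl)oxy]-3,7-dimethyloct-6-en-2-one | CC(=O)[C@](C)(O[Si](C)(C)C(C)(C)C)CCC=C(C)C | intermediate
14 | tert-butyl (4R)-4-[(tert-butyldimethylsilyl)oxy]-4,8-dimethyl-3-oxonon-7-enoate | CC(C)(C)OC(=O)CC(=O)[C@](C)(O[Si](C)(C)C(C)(C)C)CCC=C(C)C | intermediate
15 | tert-butyl (4R,7E)-4-[(tert-butyldimethylsilyl)oxy]-9-hydroxy-4,8-dimethyl-3-oxonon-7-enoate (not isolated) | CC(C)(C)OC(=O)CC(=O)[C@](C)(O[Si](C)(C)C(C)(C)C)CC/C=C(\C)CO | intermediate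
16 | tert-butyl (4R,7E)-4-[(tert-butyldimethylsilyl)oxy]-4,8-dimethyl-3,9-dioxonon-7-enoate | CC(C)(C)OC(=O)CC(=O)[C@](C)(O[Si](C)(C)C(C)(C)C)CC/C=C(\C)C=O | intermediate
17 | diisopinocampheylboron enolate of 10, boron on the C3 oxygen, C2 as =CH2 (not isolated) | C=C(OB([C@@H]1C[C@@H]2C[C@H]([C@H]1C)C2(C)C)[C@@H]1C[C@@H]2C[C@H]([C@H]1C)C2(C)C)[C@H](O[Si](CC)(CC)CC)/C=C(\C)COCc1ccc(OC)cc1 | intermediate
18 | tert-butyl (4R,7E,9R,12R,13E)-4-[(tert-butyldimethylsilyl)oxy]-9-hydroxy-15-[(4-methoxybenzyl)oxy]-4,8,14-trimethyl-3,11-dioxo-12-[(triethylsilyl)oxy]pentadeca-7,13-dienoate | CC(C)(C)OC(=O)CC(=O)[C@](C)(O[Si](C)(C)C(C)(C)C)CC/C=C(\C)[C@H](O)CC(=O)[C@H](O[Si](CC)(CC)CC)/C=C(\C)COCc1ccc(OC)cc1 | intermediate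
19 | tert-butyl (4R,7E,9R,12R,13E)-4,9-bis[(tert-butyldimethylsilyl)oxy]-15-[(4-methoxybenzyl)oxy]-4,8,14-trimethyl-3,11-dioxo-12-[(triethylsilyl)oxy]pentadeca-7,13-dienoate | CC(C)(C)OC(=O)CC(=O)[C@](C)(O[Si](C)(C)C(C)(C)C)CC/C=C(\C)[C@H](O[Si](C)(C)C(C)(C)C)CC(=O)[C@H](O[Si](CC)(CC)CC)/C=C(\C)COCc1ccc(OC)cc1 | intermediate
20 | tert-butyl (4R,7E,9R,12R,13E)-4,9-bis[(tert-butyldimethylsilyl)oxy]-12-hydroxy-15-[(4-methoxybenzyl)oxy]-4,8,14-trimethyl-3,11-dioxopentadeca-7,13-dienoate | CC(C)(C)OC(=O)CC(=O)[C@](C)(O[Si](C)(C)C(C)(C)C)CC/C=C(\C)[C@H](O[Si](C)(C)C(C)(C)C)CC(=O)[C@H](O)/C=C(\C)COCc1ccc(OC)cc1 | intermediate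
21 | tert-butyl (4R,7E,9R,12R,13E)-4,9-bis[(tert-butyldimethylsilyl)oxy]-12-{[2-(diethoxyphosphoryl)propanoyl]oxy}-15-[(4-methoxybenzyl)oxy]-4,8,14-trimethyl-3,11-dioxopentadeca-7,13-dienoate, epimers at the phosphonate carbon | CC(C)(C)OC(=O)CC(=O)[C@](C)(O[Si](C)(C)C(C)(C)C)CC/C=C(\C)[C@H](O[Si](C)(C)C(C)(C)C)CC(=O)[C@H](OC(=O)C(C)P(=O)(OCC)OCC)/C=C(\C)COCc1ccc(OC)cc1 | intermediate
22 | tert-butyl (4R,7E,9R)-4,9-bis[(tert-butyldimethylsilyl)oxy]-10-{(2R)-2-[(1E)-3-[(4-methoxybenzyl)oxy]-2-methylprop-1-en-1-yl]-4-methyl-5-oxo-2,5-dihydrofuran-3-yl}-4,8-dimethyl-3-oxodec-7-enoate | CC(C)(C)OC(=O)CC(=O)[C@](C)(O[Si](C)(C)C(C)(C)C)CC/C=C(\C)[C@H](O[Si](C)(C)C(C)(C)C)CC1=C(C)C(=O)O[C@@H]1/C=C(\C)COCc1ccc(OC)cc1 | intermediate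
23 | tert-butyl (4R,7E,9R)-4,9-bis[(tert-butyldimethylsilyl)oxy]-10-{(2R)-2-[(1E)-3-hydroxy-2-methylprop-1-en-1-yl]-4-methyl-5-oxo-2,5-dihydrofuran-3-yl}-4,8-dimethyl-3-oxodec-7-enoate | CC(C)(C)OC(=O)CC(=O)[C@](C)(O[Si](C)(C)C(C)(C)C)CC/C=C(\C)[C@H](O[Si](C)(C)C(C)(C)C)CC1=C(C)C(=O)O[C@@H]1/C=C(\C)CO | intermediate
24 | acylketene from 23 by loss of tert-butanol: O=C=C10H–C11(=O)– on the chain of 23 (not isolated) | O=C=CC(=O)[C@](C)(O[Si](C)(C)C(C)(C)C)CC/C=C(\C)[C@H](O[Si](C)(C)C(C)(C)C)CC1=C(C)C(=O)O[C@@H]1/C=C(\C)CO | intermediate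
25 | 16-membered allyl β-keto macrolactone fused at C3–C6 to the α-methylbutenolide; ring path C1–C2–C3–C6–C7=C8(CH3)–C9–O–C(=O)–C10–C11(=O)–C12(CH3)–C13–C14–C15=C16(CH3); tert-butyldimethylsilyl ethers at C1 and C12; 1R,6R,12R; 7E,15E | CC(C)(C)[Si](C)(C)O[C@@H]1CC2=C(C)C(=O)O[C@@H]2/C=C(\C)COC(=O)CC(=O)[C@](C)(O[Si](C)(C)C(C)(C)C)CC/C=C/1C | intermediate
26 | 14-membered carbocyclic C11 ketone fused to the butenolide; tert-butyldimethylsilyl ethers at C1 and C12; 1R,6R,12R; 7E,15E | CC(C)(C)[Si](C)(C)O[C@@H]1CC2=C(C)C(=O)O[C@@H]2/C=C(\C)CCC(=O)[C@](C)(O[Si](C)(C)C(C)(C)C)CC/C=C/1C | intermediate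
27 | as 26 with free C1 hydroxyl; 1R,6R,12R | O[C@@H]1CC2=C(C)C(=O)O[C@@H]2/C=C(\C)CCC(=O)[C@](C)(O[Si](C)(C)C(C)(C)C)CC/C=C/1C | intermediate
28 | as 26 with C1 acetate; 1R,6R,12R | CC(=O)O[C@@H]1CC2=C(C)C(=O)O[C@@H]2/C=C(\C)CCC(=O)[C@](C)(O[Si](C)(C)C(C)(C)C)CC/C=C/1C | intermediate
29 | C11 carbinol with C1 acetate and C12 tert-butyldimethylsilyl ether; 1R,6R,11R,12R | CC(=O)O[C@@H]1CC2=C(C)C(=O)O[C@@H]2/C=C(\C)CC[C@@H](O)[C@](C)(O[Si](C)(C)C(C)(C)C)CC/C=C/1C | intermediate
30 | C11,C12-diol with C1 acetate; 1R,6R,11R,12R | CC(=O)O[C@@H]1CC2=C(C)C(=O)O[C@@H]2/C=C(\C)CC[C@@H](O)[C@](C)(O)CC/C=C/1C | intermediate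
31 | CNP0302675.1: 14-membered carbocycle fused to the α-methylbutenolide, C1 acetate, cis C11–C12 epoxide; 1R,6R,11S,12R; 7E,15E | CC(=O)O[C@@H]1CC2=C(C)C(=O)O[C@@H]2/C=C(\C)CC[C@@H]2O[C@]2(C)CC/C=C/1C | target

## Step count and least certain steps

Total: 25 steps. Longest linear sequence: 21 steps (steps 1–8 and 13–25, from 1); the branch from 11 has 4 steps (9–12).

Step 20 (key step). The ion pair may separate, so that allylation becomes intermolecular and gives oligomers. The enolate may attack C7 and give the 12-membered isomer. The allylic C6–O lactone bond may ionise reversibly and scramble C6, or open to a diene. The enolate may also take the acidic C6–H before it finds C9. Fallback, from 23 back to 26: 23 is converted with methyl chloroformate and pyridine into the allylic methyl carbonate F1. Pd(PPh3)4 in THF at high dilution ionises the carbonate; the methoxide set free deprotonates the β-keto ester, the strongest acid present, and the stabilised enolate closes the 14-membered ring at C9 (Tsuji–Trost macrocyclisation) to give the C10 tert-butyl ester F2. Cleavage of the tert-butyl ester with Me3SiOTf/2,6-lutidine and decarboxylation on aqueous work-up and gentle warming gives 26. Here the nucleophile exists before ionisation and no macrolactone is needed.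

Step 13. Facial control by the isopinocampheyl ligands in methyl-ketone aldols is only moderate and may be eroded by a 1,4-bias from C6. Some enolisation towards C6 or proton transfer from the β-keto ester of 16 to the enolate would lower conversion. Fallback, from 10 back to 18: 10 is converted into its kinetic trimethylsilyl enol ether F3 (LiN(SiMe3)2, Me3SiCl, THF, −78 °C). F3 is added to 16 in a Mukaiyama aldol reaction promoted by SiCl4 and a catalytic chiral bisphosphoramide (the antipode that favours re-face attack). No basic enolate is present, the aldolate is hydrolysed on work-up to 18, and any 1S epimer is removed by chromatography at 18 or 19.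

Step 10. Oxidation at the hindered vinyl group next to a quaternary silyloxy carbon may be slow or may turn anti-Markovnikov, giving the aldehyde. Fallback, from 12 back to 16, bypassing steps 10–12:
- mCPBA epoxidises the trisubstituted alkene of 12 selectively to epoxide F4.
- Ozonolysis of the remaining vinyl group gives aldehyde F5.
- The lithium enolate of tert-butyl acetate adds to give β-hydroxy ester F6.
- Dess–Martin oxidation gives β-keto ester F7.
- H5IO6 cleaves the epoxide to aldehyde F8.
- 2-(Triphenylphosphoranylidene)propanal converts F8 into the E-enal 16.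
This sequence is three steps longer but avoids the Wacker step, the enolate acylation and the exposure of the β-keto ester to SeO2.

Step 17. The amine base may epimerise C6, which is α to the ketone and allylic before ring closure and γ to the lactone after it, or may cause loss of the C1 silyloxy group by β-elimination. Fallback, from 20 back to 22: 20 is acylated with 2-bromopropanoyl bromide and pyridine to the α-bromo ester F9. SmI2 in THF at −78 °C effects an intramolecular Reformatsky addition to the C3 ketone, giving β-hydroxy lactone F10. Dehydration with SOCl2/pyridine at 0 °C towards the acidic C4–H gives 22 without any carbanion-generating base.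

Step 24. The hindered tertiary silyl ether may be cleaved only slowly, and prolonged acid may ionise the allylic acetate or the allylic lactone bond. Fallback, from 29 to 31, bypassing 30: the C11 hydroxyl of 29 is converted with MsCl/Et3N at 0 °C into mesylate F11. Buffered fluoride (n-Bu4NF/AcOH, or tris(dimethylamino)sulfonium difluorotrimethylsilicate) then removes the tertiary silyl group, and the C12 alkoxide so formed displaces the mesylate with inversion at C11, giving 31 directly.

## Further compounds

F1 | step 20 | methyl carbonate of 23 at the C9 oxygen | CC(C)(C)OC(=O)CC(=O)[C@](C)(O[Si](C)(C)C(C)(C)C)CC/C=C(\C)[C@H](O[Si](C)(C)C(C)(C)C)CC1=C(C)C(=O)O[C@@H]1/C=C(\C)COC(=O)OC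
F2 | step 20 | 14-membered ketone as 26 with a tert-butoxycarbonyl group on C10 (C10 epimers) | CC(C)(C)[Si](C)(C)O[C@@H]1CC2=C(C)C(=O)O[C@@H]2/C=C(\C)CC(C(=O)OC(C)(C)C)C(=O)[C@](C)(O[Si](C)(C)C(C)(C)C)CC/C=C/1C
F3 | step 13 | trimethylsilyl enol ether of 10 at C2=C3 | C=C(O[Si](C)(C)C)[C@H](O[Si](CC)(CC)CC)/C=C(\C)COCc1ccc(OC)cc1
F4 | step 10 | tert-butyl{[(3R)-5-(3,3-dimethyloxiran-2-yl)-3-methylpent-1-en-3-yl]oxy}dimethylsilane (epoxide epimers) | C=C[C@](C)(O[Si](C)(C)C(C)(C)C)CCC1OC1(C)C
F5 | step 10 | (2R)-2-[(tert-butyldimethylsilyl)oxy]-4-(3,3-dimethyloxiran-2-yl)-2-methylbutanal | O=C[C@](C)(O[Si](C)(C)C(C)(C)C)CCC1OC1(C)C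
F6 | step 10 | tert-butyl (4R)-4-[(tert-butyldimethylsilyl)oxy]-6-(3,3-dimethyloxiran-2-yl)-3-hydroxy-4-methylhexanoate (C3 epimers) | CC(C)(C)OC(=O)CC(O)[C@](C)(O[Si](C)(C)C(C)(C)C)CCC1OC1(C)C
F7 | step 10 | tert-butyl (4R)-4-[(tert-butyldimethylsilyl)oxy]-6-(3,3-dimethyloxiran-2-yl)-4-methyl-3-oxohexanoate | CC(C)(C)OC(=O)CC(=O)[C@](C)(O[Si](C)(C)C(C)(C)C)CCC1OC1(C)C
F8 | step 10 | tert-butyl (4R)-4-[(tert-butyldimethylsilyl)oxy]-4-methyl-3,7-dioxoheptanoate | CC(C)(C)OC(=O)CC(=O)[C@](C)(O[Si](C)(C)C(C)(C)C)CCC=O
F9 | step 17 | 2-bromopropanoate of 20 at the C6 oxygen (epimers at the bromide carbon) | CC(C)(C)OC(=O)CC(=O)[C@](C)(O[Si](C)(C)C(C)(C)C)CC/C=C(\C)[C@H](O[Si](C)(C)C(C)(C)C)CC(=O)[C@H](OC(=O)C(C)Br)/C=C(\C)COCc1ccc(OC)cc1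
F10 | step 17 | β-hydroxy γ-lactone: as 22 with C3 hydroxyl and C4 hydrogen in place of the C3=C4 double bond (C3 and C4 epimers) | CC(C)(C)OC(=O)CC(=O)[C@](C)(O[Si](C)(C)C(C)(C)C)CC/C=C(\C)[C@H](O[Si](C)(C)C(C)(C)C)CC1(O)C(C)C(=O)O[C@@H]1/C=C(\C)COCc1ccc(OC)cc1
F11 | step 24 | C11 methanesulfonate of 29 | CC(=O)O[C@@H]1CC2=C(C)C(=O)O[C@@H]2/C=C(\C)CC[C@@H](OS(C)(=O)=O)[C@](C)(O[Si](C)(C)C(C)(C)C)CC/C=C/1C
A1 | alternative 1 | propargylic alcohol (4R,5E)-8-[(2S,3R)-3-{2-[(tert-butyldimethylsilyl)oxy]ethyl}-3-methyloxiran-2-yl]-6-methyloct-5-en-2-yn-4-ol | CC#C[C@H](O)/C=C(\C)CC[C@@H]1O[C@]1(C)CCO[Si](C)(C)C(C)(C)C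
A2 | alternative 1 | (1,3-dioxolan-2-ylmethyl)magnesium bromide | Br[Mg]CC1OCCO1
A3 | alternative 1 | butenolide with C1 as dioxolane acetal and the C6–C14 chain | CC1=C(CC2OCCO2)[C@@H](/C=C(\C)CC[C@@H]3O[C@]3(C)CCO[Si](C)(C)C(C)(C)C)OC1=O
A4 | alternative 2 | linear C6 enal with C3≡C4 trimethylsilylalkyne, C1 silyl ether and C11–C12 epoxide | O=C/C=C(\C)CC[C@@H]1O[C@]1(C)CC/C=C(\C)[C@H](O[Si](C)(C)C(C)(C)C)CC#C[Si](C)(C)C
A5 | alternative 2 | macrocyclic α-trimethylsilyl butenolide with C1 silyl ether | CC(C)(C)[Si](C)(C)O[C@@H]1CC2=C([Si](C)(C)C)C(=O)O[C@@H]2/C=C(\C)CC[C@@H]2O[C@]2(C)CC/C=C/1C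
A6 | alternative 3 | seco keto-enal: C3 methyl ketone with C6 4-methoxybenzyl ether, C11–C12 epoxide and C1 enal | CC(=O)[C@H](OCc1ccc(OC)cc1)/C=C(\C)CC[C@@H]1O[C@]1(C)CC/C=C(\C)C=O
A7 | alternative 3 | 14-membered β-hydroxy ketone | O[C@@H]1CC(=O)[C@H](OCc2ccc(OC)cc2)/C=C(\C)CC[C@@H]2O[C@]2(C)CC/C=C/1C
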